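**Plan**

1. Numbering (abietane style): C10 is the quaternary carbon carrying the methyl group and the chain C1–C2–C3 (C3 = carboxyl carbon); C5 is the CH carrying the isopropenyl carbon C4; C6 is the ring CH2; C7 is the ring ketone; ring C is the arene C8, C9, C11–C14 (C9 on C10; O on C11, C12, C14; isopropyl on C13).
2. Retrosynthesis: the phenols are masked as acetates; C3–C4 is reconnected (acid plus isopropenyl from an ε-lactone, from a C3 ketone), which restores ring A cis-fused to ring B; C5–C6 and C9–C10 are then cut together; last, the ester tether O(C3)–CO–C6 is cut to a methyl aroylacetate and (S)-2,2,4-trimethylcyclohex-3-en-1-ol.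
3. Enabling feature: the C7 ketone has an enolizable C6 and a free ortho carbon C9, a 1,4 pair that can add as radical donor and radical acceptor across a C5=C10 alkene. The C3 carboxyl and the C4 isopropenyl group are the two ends of one severed ring A bond, so that alkene can sit in a ring A cyclohexene whose C3 oxygen lies 1,3 to C5.
4. Forward: ring C is completed first from 1,2,4-trimethoxybenzene; the ring A alcohol is attached as a β-keto ester; one oxidation with Mn(OAc)3 closes the δ-lactone ring and then ring B; the helper carboxyl leaves as CO2; ring A is cut by Baeyer–Villiger oxidation and eliminative lactone opening; the phenols are freed last.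
5. Stereochemistry: the C3 carbinol (Corey–Bakshi–Shibata reduction) delivers C6 to its own face at C5, and the lactone bridge forces the C10–C9 bond onto the same face (cis fusion, i.e. isopropenyl cis to the acid chain); C3 is oxidized away later.

Key step: step 8

**Step 1**
Reactants: 1 1,2,4-trimethoxybenzene
Product: 3 2-(2,3,6-trimethoxyphenyl)propan-2-ol, via (2,3,6-trimethoxyphenyl)lithium 2 (not isolated)
Conditions: n-BuLi, THF, 0 °C to rt; acetone, −78 °C to rt; H2O
Reagents that add atoms: acetone, CC(C)=O
Why: directed ortho-lithiation removes the ring hydrogen flanked by two methoxy groups, and the aryllithium adds to the ketone (1,2-addition).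

**Step 2**
Reactants: 3 2-(2,3,6-trimethoxyphenyl)propan-2-ol
Product: 4 1,2,4-trimethoxy-3-(propan-2-yl)benzene
Conditions: Et3SiH, CF3CO2H, CH2Cl2, 0 °C to rt
Reagents that add atoms: none
Why: ionic hydrogenation, in which the tertiary benzylic cation stabilized by two ortho methoxy groups is trapped by hydride from the silane.

**Step 3**
Reactants: 4 1,2,4-trimethoxy-3-(propan-2-yl)benzene; 5 methyl 3-chloro-3-oxopropanoate
Product: 6 methyl 3-oxo-3-[2,4,5-trimethoxy-3-(propan-2-yl)phenyl]propanoate
Conditions: SnCl4, CH2Cl2, 0 °C to rt
Reagents that add atoms: none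
Why: Friedel–Crafts acylation should go to the free position that is ortho to one methoxy group and para to another (the other free position is activated by one methoxy group only), and SnCl4 is mild enough to spare the methoxy group that ends up ortho to the ketone.

**Step 4**
Reactants: 7 4-methylanisole
Product: 9 4-methylcyclohex-3-en-1-one, via 1-methoxy-4-methylcyclohexa-1,4-diene 8 (not isolated)
Conditions: Li, NH3 (l), t-BuOH, THF, −78 °C; then oxalic acid (cat.), MeOH/H2O, rt
Reagents that add atoms: water, O
Why: Birch reduction leaves the methoxy and methyl groups on the two remaining double bonds, and mild hydrolysis of the enol ether should give the β,γ-unsaturated ketone without conjugation.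

**Step 5**
Reactants: 9 4-methylcyclohex-3-en-1-one
Product: 10 2,2,4-trimethylcyclohex-3-en-1-one
Conditions: t-BuOK (2.1 equiv), MeI, t-BuOH/THF, 0 °C to rt
Reagents that add atoms: iodomethane, CI
Why: the extended dienolate is alkylated twice at the carbon between carbonyl and alkene (deconjugative gem-dimethylation), which also locks the double bond in the β,γ position.

**Step 6**
Reactants: 10 2,2,4-trimethylcyclohex-3-en-1-one
Product: 11 (S)-2,2,4-trimethylcyclohex-3-en-1-ol
Conditions: (R)-2-methyl-CBS-oxazaborolidine [(3aR)-1-methyl-3,3-diphenyltetrahydro-1H,3H-pyrrolo[1,2-c][1,3,2]oxazaborole] (cat.), BH3·SMe2, THF, −20 °C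
Reagents that add atoms: none
Why: Corey–Bakshi–Shibata reduction, in which the ketone binds with its quaternary α-carbon as the large group turned away from the catalyst, so that hydride should reach the face that gives the (S)-carbinol.

**Step 7**
Reactants: 6 methyl 3-oxo-3-[2,4,5-trimethoxy-3-(propan-2-yl)phenyl]propanoate; 11 (S)-2,2,4-trimethylcyclohex-3-en-1-ol
Product: 12 (1S)-2,2,4-trimethylcyclohex-3-en-1-yl 3-oxo-3-[2,4,5-trimethoxy-3-(propan-2-yl)phenyl]propanoate
Conditions: 4-(dimethylamino)pyridine (cat.), toluene, reflux, 4 Å molecular sieves (removal of MeOH)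
Reagents that add atoms: none
Why: amine-catalyzed transesterification of an enolizable β-keto ester, driven by removal of methanol, tolerates hindered secondary alcohols and does not touch the carbinol C–O bond, so the configuration is kept.

**Step 8**
Reactants: 12 (1S)-2,2,4-trimethylcyclohex-3-en-1-yl 3-oxo-3-[2,4,5-trimethoxy-3-(propan-2-yl)phenyl]propanoate
Product: 13 lactone-bridged tetracycle (cis-A/B-fused 11,12,14-trimethoxyabieta-8,11,13-trien-7-one whose C3 oxygen is joined through a carbonyl group to C6 as a δ-lactone; C3–O, C5–C6 and C10–C9 all on one face of ring A; 3S)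
Conditions: Mn(OAc)3·2H2O (2.2 equiv), degassed AcOH, 70 °C, argon
Reagents that add atoms: none
Why: Mn(OAc)3 forms the trivalent manganese enolate of the β-keto ester and releases the C6 radical, which adds 6-exo-trig to C5 of the ring A alkene (closing the δ-lactone ring and leaving a tertiary radical at C10); this radical attacks the free ortho carbon C9 of the aroyl ring (six-membered closure of ring B, 6-endo with respect to the C8–C9 bond), and a second equivalent of Mn(OAc)3 oxidizes the cyclohexadienyl radical, which loses a proton to restore ring C. The closest known reaction type is the Mn(OAc)3-mediated oxidative free-radical cyclization of unsaturated β-keto esters, including its lactone-forming variant with the alkene in the alcohol part and its termination by homolytic aromatic substitution, together with the α-tetralone synthesis from aryl ketones and alkenes under the same oxidant. C5 is set by the C3 oxygen, because the three-atom tether can reach only the alkene face syn to the axial C3–O bond; C6 is set because the aroyl group takes the equatorial position on the new lactone ring, away from the C4 methyl groups; C10 is set because C6 is then axial on ring A and a six-membered ring B can close only on the same face (a trans fusion would have to span two anti-axial bonds). Attack at C5 and not at C10 follows from the smaller ring and the tertiary radical that results, and the site on the arene is fixed because the other ortho position carries a methoxy group. The step needs arene attack to outrun oxidation of the tertiary radical, so no Cu(OAc)2 is added, and only a slight excess of oxidant is used to spare the remaining acidic C6–H of the product.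

**Step 9**
Reactants: 13 lactone-bridged tetracycle
Product: 15 (3S)-3-hydroxy-11,12,14-trimethoxyabieta-8,11,13-trien-7-one with cis A/B fusion (C5 and C10 as in 21), via C6 carboxylic acid 14 (not isolated)
Conditions: LiOH, THF/H2O, 40 °C; then aqueous HCl to pH 2, 60 °C
Reagents that add atoms: none
Why: saponification of the lactone and thermal decarboxylation of the β-keto acid remove the tether and its helper carbon, while C5 and C10 have no path to epimerize.

**Step 10**
Reactants: 15 (3S)-3-hydroxy-11,12,14-trimethoxyabieta-8,11,13-trien-7-one (cis A/B)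
Product: 16 11,12,14-trimethoxyabieta-8,11,13-triene-3,7-dione with cis A/B fusion
Conditions: Dess–Martin periodinane, CH2Cl2, rt
Reagents that add atoms: none
Why: Dess–Martin oxidation of the secondary alcohol is neutral and fast, and the neighbouring C4 is quaternary, so nothing can epimerize.

**Step 11**
Reactants: 16 11,12,14-trimethoxyabieta-8,11,13-triene-3,7-dione (cis A/B)
Product: 18 11,12,14-triacetoxyabieta-8,11,13-triene-3,7-dione with cis A/B fusion, via triphenol diketone 17 (not isolated)
Conditions: BBr3, CH2Cl2, −78 to 0 °C; MeOH, concentrate; then Ac2O, pyridine, 4-(dimethylamino)pyridine (cat.), CH2Cl2, rt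
Reagents that add atoms: acetic anhydride, CC(=O)OC(C)=O
Why: Lewis acid cleavage of the three aryl methyl ethers is done while the molecule holds no alkene and no tertiary ester, and immediate acetylation protects the air-sensitive triol and makes ring C electron-poor for the next step.

**Step 12**
Reactants: 18 11,12,14-triacetoxyabieta-8,11,13-triene-3,7-dione (cis A/B)
Product: 19 ε-lactone of 18 (oxygen inserted between C3 and C4; seven-membered ring A lactone with the C3 carbonyl)
Conditions: mCPBA, CH2Cl2, rt
Reagents that add atoms: 3-chloroperoxybenzoic acid, OOC(=O)c1cccc(Cl)c1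
Why: Baeyer–Villiger oxidation with migration of the quaternary carbon C4 should be selective for the ring A ketone, because at C7 neither the acetoxylated aryl group nor the primary C6 migrates readily.

**Step 13**
Reactants: 19 ε-lactone
Product: 20 3-[(1R,2S)-5,7,8-triacetoxy-1-methyl-4-oxo-6-(propan-2-yl)-2-(prop-1-en-2-yl)-1,2,3,4-tetrahydronaphthalen-1-yl]propanoic acid
Conditions: p-TsOH·H2O (cat.), CH2Cl2, rt to 40 °C
Reagents that add atoms: none
Why: acid-catalyzed alkyl–oxygen cleavage of the tertiary lactone (E1) with loss of a methyl proton should give the isopropenyl group and the free C3 acid, and the acetates keep the phenol oxygens from trapping the C4 cation.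

**Step 14**
Reactants: 20 triacetoxy seco acid
Product: 21 3-[(1R,2S)-5,7,8-trihydroxy-1-methyl-4-oxo-6-(propan-2-yl)-2-(prop-1-en-2-yl)-1,2,3,4-tetrahydronaphthalen-1-yl]propanoic acid
Conditions: K2CO3, degassed MeOH, 0 °C to rt, argon; then 1 M HCl, 0 °C
Reagents that add atoms: none
Why: base-mediated methanolysis of the aryl acetates leaves the alkene, the ketone and the acid untouched, and exclusion of air with an acidic quench should keep the triol in its reduced form.

**Compound list**

1 | 1,2,4-trimethoxybenzene | COc1ccc(OC)c(OC)c1 | starting material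
2 | (2,3,6-trimethoxyphenyl)lithium | [Li]c1c(OC)ccc(OC)c1OC | intermediate
3 | 2-(2,3,6-trimethoxyphenyl)propan-2-ol | CC(C)(O)c1c(OC)ccc(OC)c1OC | intermediate
4 | 1,2,4-trimethoxy-3-(propan-2-yl)benzene | CC(C)c1c(OC)ccc(OC)c1OC | intermediate
5 | methyl 3-chloro-3-oxopropanoate | COC(=O)CC(=O)Cl | starting material
6 | methyl 3-oxo-3-[2,4,5-trimethoxy-3-(propan-2-yl)phenyl]propanoate | COC(=O)CC(=O)c1cc(OC)c(OC)c(C(C)C)c1OC | intermediate
7 | 4-methylanisole | COc1ccc(C)cc1 | starting material
8 | 1-methoxy-4-methylcyclohexa-1,4-diene | COC1=CCC(C)=CC1 | intermediate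
9 | 4-methylcyclohex-3-en-1-one | CC1=CCC(=O)CC1 | intermediate
10 | 2,2,4-trimethylcyclohex-3-en-1-one | CC1=CC(C)(C)C(=O)CC1 | intermediate
11 | (S)-2,2,4-trimethylcyclohex-3-en-1-ol | CC1=CC(C)(C)[C@@H](O)CC1 | intermediate
12 | (1S)-2,2,4-trimethylcyclohex-3-en-1-yl 3-oxo-3-[2,4,5-trimethoxy-3-(propan-2-yl)phenyl]propanoate | CC1=CC(C)(C)[C@@H](OC(=O)CC(=O)c2cc(OC)c(OC)c(C(C)C)c2OC)CC1 | intermediate
13 | lactone-bridged tetracycle (δ-lactone O(C3)–CO–C6 on cis-A/B-fused 11,12,14-trimethoxyabieta-8,11,13-trien-7-one) | C[C@]12CC[C@@H]3OC(=O)[C@H](C(=O)c4c(OC)c(C(C)C)c(OC)c(OC)c41)[C@H]2C3(C)C | intermediate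
14 | C6 carboxylic acid of 15 (β-keto acid; C6 configurationally labile) | C[C@@]12CC[C@H](O)C(C)(C)[C@@H]1[C@H](C(=O)O)C(=O)c3c(OC)c(C(C)C)c(OC)c(OC)c32 | intermediate
15 | (3S)-3-hydroxy-11,12,14-trimethoxyabieta-8,11,13-trien-7-one, cis A/B | C[C@@]12CC[C@H](O)C(C)(C)[C@@H]1CC(=O)c3c(OC)c(C(C)C)c(OC)c(OC)c32 | intermediate
16 | 11,12,14-trimethoxyabieta-8,11,13-triene-3,7-dione, cis A/B | C[C@@]12CCC(=O)C(C)(C)[C@@H]1CC(=O)c3c(OC)c(C(C)C)c(OC)c(OC)c32 | intermediate
17 | 11,12,14-trihydroxyabieta-8,11,13-triene-3,7-dione, cis A/B | C[C@@]12CCC(=O)C(C)(C)[C@@H]1CC(=O)c3c(O)c(C(C)C)c(O)c(O)c32 | intermediate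
18 | 11,12,14-triacetoxyabieta-8,11,13-triene-3,7-dione, cis A/B | C[C@@]12CCC(=O)C(C)(C)[C@@H]1CC(=O)c3c(OC(C)=O)c(C(C)C)c(OC(C)=O)c(OC(C)=O)c32 | intermediate
19 | ε-lactone of 18 (O between C3 and C4) | C[C@@]12CCC(=O)OC(C)(C)[C@@H]1CC(=O)c3c(OC(C)=O)c(C(C)C)c(OC(C)=O)c(OC(C)=O)c32 | intermediate
20 | 3-[(1R,2S)-5,7,8-triacetoxy-1-methyl-4-oxo-6-(propan-2-yl)-2-(prop-1-en-2-yl)-1,2,3,4-tetrahydronaphthalen-1-yl]propanoic acid | C=C(C)[C@@H]1CC(=O)c2c(OC(C)=O)c(C(C)C)c(OC(C)=O)c(OC(C)=O)c2[C@]1(C)CCC(=O)O | intermediate
21 | 3-[(1R,2S)-5,7,8-trihydroxy-1-methyl-4-oxo-6-(propan-2-yl)-2-(prop-1-en-2-yl)-1,2,3,4-tetrahydronaphthalen-1-yl]propanoic acid | C=C(C)[C@@H]1CC(=O)c2c(O)c(C(C)C)c(O)c(O)c2[C@]1(C)CCC(=O)O | target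

**Step count**

Total steps: 14. Longest linear sequence: 11 steps (steps 1–3 and 7–14; the branch through steps 4–6 and 7–14 is equally long).

**Steps most likely to fail**

Step 8. The ester must rotate out of its preferred conformation before C6 can reach C5, so the C6 radical may be quenched or oxidized before it cyclizes. The oxidant may also take the tertiary C10 radical before it attacks the arene, and the product still has an oxidizable C6–H. The fallback sets out from 12 and comes back at 13. Bromination of 12 between the two carbonyl groups (NBS, NH4OAc cat., Et2O, 0 °C) would give the α-bromo β-keto ester F1. Displacement with EtOCS2K (acetone, 0 °C) would give the S-alkyl O-ethyl xanthate F2. Heating F2 with dilauroyl peroxide, added in portions up to a full equivalent (chlorobenzene, reflux), would run the same two ring closures as a degenerative xanthate-transfer chain. There the C6 radical is regenerated many times and can wait for the ester to rotate, no metal oxidant is present to intercept the C10 radical, and the peroxide oxidizes only the final cyclohexadienyl radical.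

Step 13. The C4 cation may lose the C5 proton instead of a methyl proton (a tetrasubstituted alkene and loss of the C5 stereocenter), may rearrange by hydride shift, or may simply return to the lactone. The fallback sets out from 18 and comes back at 20, and it also bypasses step 12. Reduction of the ring A ketone of 18 (NaBH4, EtOH/THF, −20 °C; the hindered, conjugated aryl ketone should react more slowly) would give the C3 alcohol F3, of which either C3 epimer serves. Pb(OAc)4 with Cu(OAc)2 (cat.) and pyridine in benzene at 80 °C would generate the C3 alkoxy radical, whose β-scission breaks C3–C4. Cu(OAc)2 would then turn the tertiary C4 radical into the less substituted alkene by loss of a methyl hydrogen, giving the isopropenyl aldehyde F4 without a free C4 cation. Pinnick oxidation (NaClO2, NaH2PO4, 2-methyl-2-butene, t-BuOH/H2O) would give 20.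

Step 14. The electron-rich triol, present as its phenoxide during deacetylation, may be oxidized by traces of air to the para-quinone. The fallback sets out from 20 and comes back at 21. The acetates would be removed with K2CO3 in MeOH open to air, so that the triol is oxidized on purpose to the stable hydroxy-para-quinone F5 (carbonyl groups at C11 and C14, hydroxyl at C12), which can be purified after acidification. Reduction with aqueous Na2S2O4 in a two-phase mixture with EtOAc under argon would then give 21 as the last operation under neutral, reducing conditions.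

**Further compounds**

F1 | step 8 | (1S)-2,2,4-trimethylcyclohex-3-en-1-yl 2-bromo-3-oxo-3-[2,4,5-trimethoxy-3-(propan-2-yl)phenyl]propanoate (both epimers at the brominated carbon) | CC1=CC(C)(C)[C@@H](OC(=O)C(Br)C(=O)c2cc(OC)c(OC)c(C(C)C)c2OC)CC1
F2 | step 8 | (1S)-2,2,4-trimethylcyclohex-3-en-1-yl 2-[(ethoxycarbonothioyl)sulfanyl]-3-oxo-3-[2,4,5-trimethoxy-3-(propan-2-yl)phenyl]propanoate (both epimers at the sulfur-bearing carbon) | CC1=CC(C)(C)[C@@H](OC(=O)C(SC(=S)OCC)C(=O)c2cc(OC)c(OC)c(C(C)C)c2OC)CC1
F3 | step 13 | 11,12,14-triacetoxy-3-hydroxyabieta-8,11,13-trien-7-one, cis A/B (either C3 epimer) | C[C@@]12CCC(O)C(C)(C)[C@@H]1CC(=O)c3c(OC(C)=O)c(C(C)C)c(OC(C)=O)c(OC(C)=O)c32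
F4 | step 13 | 3-[(1R,2S)-5,7,8-triacetoxy-1-methyl-4-oxo-6-(propan-2-yl)-2-(prop-1-en-2-yl)-1,2,3,4-tetrahydronaphthalen-1-yl]propanal | C=C(C)[C@@H]1CC(=O)c2c(OC(C)=O)c(C(C)C)c(OC(C)=O)c(OC(C)=O)c2[C@]1(C)CCC=O
F5 | step 14 | 3-[(1R,2S)-7-hydroxy-1-methyl-4,5,8-trioxo-6-(propan-2-yl)-2-(prop-1-en-2-yl)-1,2,3,4,5,8-hexahydronaphthalen-1-yl]propanoic acid | C=C(C)[C@@H]1CC(=O)C2=C(C(=O)C(O)=C(C(C)C)C2=O)[C@]1(C)CCC(=O)O
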